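Early on, while the feed runs, the starting complex in Saturday's flask climbs, and the readings peak at 78.3% of the charge at 1.04 d, where the feed of 1.04 d ends.

| setting | Saturday's | Thursday's | flask |
|---|---|---|---|
| starting complex | 0.10 M (fed, over 25 h) | 0.10 M (fed, over 25 h) | 0.10 M (fed, over 25 h) |
| incoming ligand | 0.20 M | 0.20 M | 0.200 M |
| scavenger | 0.12 M | 0.24 M | 0.120 M |
| remark | the very flask that is asked about, followed so far; the fed solution adds 0.20 times the starting volume | run made earlier; the fed solution adds 0.20 times the starting volume | the fed solution adds 0.20 times the starting volume |
| time |  |  | 10 d |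

| run | time / d | starting complex / % | complex with one exchanged / % |
|---|---|---|---|
| Saturday's | 0.208 | 19.6 | 1.5 |
| Saturday's | 0.625 | 51.6 | 7.0 |
| Saturday's | 1.04 | 78.3 | 16.0 |
| Saturday's | 1.67 | 58.6 | 23.6 |
| Saturday's | 2.50 | 38.4 | 26.7 |
| Saturday's | 3.00 | 30.6 | 27.7 |
| Saturday's | 4.00 | 20.0 | 25.4 |
| Thursday's | 0.333 | 29.2 | 1.9 |
| Thursday's | 0.500 | 42.9 | 4.8 |
| Thursday's | 0.833 | 64.9 | 11.1 |
| Thursday's | 1.04 | 78.1 | 15.9 |
| Thursday's | 1.67 | 57.6 | 23.2 |
| Thursday's | 2.50 | 39.1 | 27.0 |
| Thursday's | 4.00 | 20.3 | 26.1 |

(each reading ± 0.3 percentage points)

- percent here means starting complex units held: one side product counts as two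
- what is said of leaving ligand includes idle adduct
- amounts are per litre of the starting volume; all of the dose is in the solution fed
- the analysis behind the earlier runs scatters by 0.3 percentage points, standard deviation
- candidate steps: starting complex + incoming ligand <-> leaving ligand + complex with one exchanged; scavenger + leaving ligand -> scavenged by-product; leaving ligand + incoming ligand <-> idle adduct; complex with one exchanged + incoming ligand <-> leaving ligand + complex with two exchanged; starting complex + complex with one exchanged -> side product
- percentages count the whole charge, also what has not yet gone in
- the earlier runs do not show how much of incoming ligand is bound; that part of a forecast is a guess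

1. part of the starting complex that has reacted at 10 d
2. share of the unused incoming ligand that is free and not bound as idle adduct, at 10 d

What must the end state be? After the feed, Saturday's readings keep falling, down to 20.0% at 4.00 d, with no sign of a floor. So I expect the starting complex in Saturday's flask to go on falling, and I ask how fast.

How fast? Treat the fall as steady halving and define the half-life after the feed: the time in which the starting complex, no longer topped up, falls by a factor of 2. Saturday's readings at 1.67 d and 4.00 d give 1.50 d.

Does Thursday's run agree? With twice the scavenger, its readings give 1.55 d, so I carry Saturday's value.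

How many halvings fit? From the end of the feed to 10 d there are 5.96, which leaves 1.26% and makes 98.7% reacted.

Is that half-life really constant? No. Saturday's readings from 1.67 d to 2.50 d give 1.36 d, and those from 3.00 d to 4.00 d give 1.63 d, which is longer. So I hold 98.7% as a high estimate and expect somewhat less.

And the free share of incoming ligand? The readings do not show what is bound, so I offer no number.

The forecast gave 97.5% reacted (from 95% to 99%), under my high estimate, and 90% free (from 60% to 100%), saying “little adduct should exist yet”.

The flask reacted 97.4% of its starting complex, and 99.8% of its unused incoming ligand was free.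

    starting complex + incoming ligand ⇌ leaving ligand + complex with one exchanged (K = 37.0, k = 0.110 L mol⁻¹ h⁻¹)
    scavenger + leaving ligand → scavenged by-product (k = 10.0 L mol⁻¹ h⁻¹)
    leaving ligand + incoming ligand ⇌ idle adduct, settled at all times (K = 2.50 L mol⁻¹)
    complex with one exchanged + incoming ligand ⇌ leaving ligand + complex with two exchanged (K = 0.470, k = 0.0680 L mol⁻¹ h⁻¹)
    starting complex + complex with one exchanged → side product (k = 0.280 L mol⁻¹ h⁻¹)

At 10.0 d the flask still held 13% of its scavenger, beside leaving ligand at 6.37 × 10⁻⁴ M and idle adduct at 1.25 × 10⁻⁴ M. Going from 78.3% of starting complex at the end of the feed to 2.57% there, the flask's half-life averaged 1.82 d, longer than the 1.50 d read earlier. For the neighbour charged with 0.12 M of incoming ligand, stretching that average by the ratio of the charges, and assuming the same amount at the end of the feed, gives an estimate of 10.1% left; that neighbour holds 9.95%.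

The runs were computed from invented constants; noise was put on by code.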